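## Structural features

The target (22) is a spiro compound: ring A, a 1,1-diprenylated 5-isobutyryl cyclohexane-2,4,6-trione written as its C6 enol (C1 diprenyl carbon, C2 and C4 carbonyls, C5 acyl carbon, C6 enol carbon), shares the quaternary carbon C3 with ring B (C3, C7, C8, C9, C10, C11). Ring B is trans-fused along C8–C9 to the cyclopentane ring C (C8, C9, C12, C13, C14), and both C10 and C14 are tertiary methyl carbinols. Of the five stereocentres, C14, C8, C9 and C10 are contiguous along the terpene-derived edge, and C3 lies one methylene away from both C8 and C10. With β defined as the face of ring B that carries H8, the trans fusion locks ring B in one chair in which H8, the C10 hydroxyl and the C3–C2 bond are β and axial, while the C10 methyl and the C3–C4 bond are equatorial and the C14 hydroxyl is α (cis to C7). Fragile functions are the two tertiary alcohols (dehydration, hemiketal formation between the C10 hydroxyl and C2), the enolised β-triketone (retro-Claisen cleavage, O-alkylation) and the two prenyl alkenes (acid-induced cyclisation onto the enol, oxidation). The real difficulty is C3, because its two carbonyl arms C2 and C4 differ only in their far neighbours (C1 versus C5), so its configuration amounts to deciding which carboxyl-level carbon becomes axial and syn to the C10 oxygen. The key step exploits exactly this 1,3-diaxial pairing of C2 on C3 with C10 across C11 in ring B: an ester tether running from C2 to the carbon attached to C10 can bridge only these two axial sites of the chair that the chiral-pool atoms C8, C9 and C14 lock in place.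

## Logic of the disconnections

22 ⇒ 21. No skeletal bond is cut; the O–H at C14 is exchanged for O–SiEt3. The C14 oxygen is cis to C7 and would attack a carboxyl group on C3 (six-membered lactone) as long as ring B is open, so it is masked early and freed last. This removes one hydroxyl from every earlier step. The forward step must be a desilylation mild enough for the enolised triketone, the prenyl groups and the C10 carbinol.

21 ⇒ 19 + 20 (twice). The two C1–CH2 bonds to the prenyl groups are cut. The prenyl alkenes would not survive the iodine, selenium and tin chemistry used earlier, and C1 is the only ring A carbon that still bears hydrogen. Ten carbons and two alkenes disappear. The forward step must alkylate at carbon and not at oxygen, twice, with the C10 hydroxyl free.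

19 ⇒ 16 + 17. The bonds C1–C2 and C4–C5 are cut. In 16 the two carbons on C3 are already different (C2 a bridged lactone tied to the C10 oxygen, C4 a methyl ester), so the unsymmetrical unit C1–C6–C5 with its acyl group, all contained in 17, can be attached in a defined sense. The whole of ring A falls away in one operation and the C10 alcohol is released at the same time. The terminal carbanion of doubly deprotonated 17 must choose the lactone carbonyl before the ester, since this choice carries the C3 configuration of 16 into 19, and the second closure must occur through carbon C5.

16 ⇒ 15 ⇒ 14. The C10–O bond is cut and the C10 methyl is traced back through CH2–iodine to a methylene. The β-axial C2 carboxyl is the only group that can reach C10, so it can deliver the oxygen to the correct face and mark itself as C2 in one act. The C10 stereocentre is exchanged for an exocyclic alkene, and C2 and C4 appear as acid and ester. The forward steps need a Markovnikov 5-exo closure by the axial acid and a clean reductive removal of iodine.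

14 ⇒ 11 (key disconnection). The bond C3–C11 is cut and O–CH2 is re-formed. 14 is a γ,δ-unsaturated acid (C2–C3–C11–C10=CH2), the retron of an ester-enolate [3,3] shift, and rejoining the carboxyl oxygen to the methylene carbon turns ring B into an eight-membered allylic lactone. Ring B and the quaternary stereocentre C3 are traded for an enolisable malonate carbon with no stereochemical demand of its own. The forward step needs silylation on the lactone side, a reactive conformation with ring B as a chair, and a tether that reaches only the β-axial positions.

11 ⇒ 10 ⇒ 9. The acyl–oxygen bond C2–O of the lactone is cut and the acid is returned to a second methyl ester. This is the only heteroatom bond in the medium ring and it leads back to a symmetric malonate. The result is an open chain on ring C with two equivalent carboxyl carbons. The eight-membered closure must beat oligomerisation, so an activated half-acid under high dilution is planned instead of a transesterification of the diester; the saponification must stop after one ester.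

9 ⇒ 8. The allylic C–O bond is cut. A 2-substituted allyl alcohol is the allylic oxidation product of an isopropenyl group. The side chain returns to its unfunctionalised terpene form. The oxidation must take the methyl group and not C9–H or the malonate carbon.

8 ⇒ 6 + 7, then 6 ⇒ 5 ⇒ 4. The bond C7–C3 is cut. 7 supplies C3 together with C2 and C4 at the right oxidation level. The future ring A/B junction is separated from the terpene part, and 6 reduces by functional-group changes to 5 and 4. The forward steps need SN2 at a β-branched primary iodide and activation of the primary hydroxyl of 4 before the tertiary one is silylated.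

4 ⇒ 3 ⇒ 2. After the primary alcohol is returned to the aldehyde, the bond C8–C14 is cut. A β-hydroxy aldehyde is an aldol retron and the closure is five-membered. Ring C and the stereocentres C8 and C14 are traded for an open keto aldehyde with C9 as its only stereocentre. The forward step must avoid dehydration and must place C7 trans to the C9 substituent and the C14 oxygen cis to C7.

2 ⇒ 1. The carbonyl carbons C7 and C14 are reconnected as a ring alkene. The 1,6-dicarbonyl pattern next to an isopropenyl-bearing stereocentre is the oxidative-cleavage retron of 1, which is commercial in the required configuration. All ten terpene carbons and the configuration of C9 are bought. The cleavage must take the trisubstituted alkene only.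

## Other disconnections considered

Alternative 1: The cut is C8–C14 of ring C. In the forward direction the enamine of the aldehyde in 2 adds to the methyl ketone and gives the β-hydroxy aldehyde A1, which is the same compound as 3.
- In favour: one organocatalytic step from an oxidised form of 1 creates ring C, sets C8 and C14 relative to the bought C9, and places every terpene carbon of the target.
- Against, as the strategy-bearing step: it says nothing about C3, rings A and B or the C10 carbinol, and A1 is prone to dehydration and retro-aldol cleavage.
- Comparison: structurally this is the ring C opening of the chosen plan and not a rival, so for the terpene half the two are equal. Mechanistically it is simpler and milder than a sigmatropic ring contraction, which is a point in its favour. In step count it is neutral, because any route from 1 passes through it. It is therefore used as step 2, and the strategic role goes to the later step that fixes C3.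

Alternative 2: The cuts are C9–C10 and C7–C8. A chiral monovalent rhodium catalyst (for example [Rh(cod)Cl]2 with a chiral bisphosphine or diene ligand) would add an isopropenylboron reagent to A3 (cyclopent-2-en-1-one). The enolate would be trapped by A4 (dimethyl methylidenemalonate) to give A2, a trans-2,3-disubstituted cyclopentanone that already carries C3 with both esters.
- In favour: two C–C bonds and two stereocentres in one catalytic operation, either enantiomer available without a chiral pool, and the malonate in place after one step where the chosen plan needs five. On convergence and on step count up to the malonate stage it is the better plan. A methyl nucleophile should add anti to the C8 substituent, which is the correct sense at C14, so on that point it is equal.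
- Against: the methyl addition must be done in the presence of two esters, and the resulting alkoxide is cis to C7 and is expected to close onto the malonate as a six-membered lactone. A4 polymerises readily under nucleophilic conditions. Enolate trapping needs water-free conditions that are less developed for transfer of a 2-substituted alkenyl group.
- Comparison: structurally A2 stops at the level of 8 and leaves C3 unsolved, so the lactone and the [3,3] shift would still be needed. Mechanistically the tandem addition–Michael step is less certain than ozonolysis and aldol. The saving in steps is expected to be partly lost to the ketone-to-carbinol problem.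

Alternative 3: The cuts are C3–C7 and C8–C9. The triene A6 would be made from A7 ((R)-linalool) by allylic oxidation of its terminal methyl group and Knoevenagel condensation with 7. On heating, its alkylidene malonate diene would add across the tethered vinyl group and give the hydrindene gem-diester A5, with rings B and C formed together.
- In favour: two rings, two C–C bonds and two stereocentres in one thermal step, C14 from the chiral pool, no protecting group, and ring B reached in about three steps where the chosen plan needs nine. In bond economy it is clearly better.
- Against: C8 and C9 would have to be set relative to a C14 centre whose methyl and hydroxyl groups offer little facial bias. The trans ring fusion is not assured for this tether length. The diene is electron-poor at the terminus that must bond to an unactivated alkene, so high temperature is needed with a tertiary allylic alcohol present. A5 holds two equivalent esters and a trisubstituted C10=C11 alkene, so C3 and C10 remain open; the same carboxyl-to-C10 lactonisation logic could address them, but in the less favourable 5-endo mode.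
- Comparison: on structure and step count this alternative is the stronger one if the cycloaddition is selective. On mechanism and stereochemical reliability the chosen plan is stronger, because C8, C9 and C14 come from the pool and from an aldol with a clear bias, and its key step delivers C2 and C4 already differentiated.

Key step: step 9

Remark on the chemistry: ring A is written throughout as the C6 enol; its enol tautomers interconvert, so this choice does not affect the argument at C3, which is the only stereocentre of ring A.

Step 1
Reactants: 1 (R)-(+)-limonene
Product: 2 (3R)-6-oxo-3-(prop-1-en-2-yl)heptanal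
Conditions: O3 (1 equiv), CH2Cl2/MeOH, −78 °C; then Me2S, −78 °C → rt
Reagents that add atoms: ozone, [O-][O+]=O
Why: Ozonolysis with reductive work-up; the trisubstituted ring alkene is more electron-rich than the 1,1-disubstituted isopropenyl group and should be cleaved first when ozone is limited to one equivalent. The stereocentre (future C9) is not touched.

Step 2
Reactants: 2 (3R)-6-oxo-3-(prop-1-en-2-yl)heptanal
Product: 4 (1R,2R,3R)-2-(hydroxymethyl)-1-methyl-3-(prop-1-en-2-yl)cyclopentan-1-ol, via hydroxy aldehyde 3 (not isolated)
Conditions: piperidine (cat.), AcOH (cat.), CH2Cl2, 0 °C; then MeOH, NaBH4, 0 °C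
Reagents that add atoms: none
Why: Intramolecular enamine aldol addition (5-enolexo) of the aldehyde onto the methyl ketone forms C8–C14, and reduction in the same flask removes the aldehyde before it can dehydrate or revert. C7 should end trans to the C9 isopropenyl group (less hindered enamine face, also the thermodynamic arrangement of this epimerisable centre), and the C14 oxygen cis to C7 because the ketone oxygen is held next to the iminium nitrogen by hydrogen bonding while the methyl group points away.

Step 3
Reactants: 4 (1R,2R,3R)-2-(hydroxymethyl)-1-methyl-3-(prop-1-en-2-yl)cyclopentan-1-ol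
Product: 5 (1R,2S,3R)-2-(iodomethyl)-1-methyl-3-(prop-1-en-2-yl)cyclopentan-1-ol
Conditions: PPh3, I2, imidazole (reagent pre-formed), CH2Cl2, 0 °C → rt
Reagents that add atoms: iodine, II
Why: Appel-type iodination; only the primary alcohol forms the oxyphosphonium salt, the tertiary alcohol being too hindered, and pre-forming the phosphonium reagent keeps free iodine away from the alkene. No stereocentre is affected.

Step 4
Reactants: 5 (1R,2S,3R)-2-(iodomethyl)-1-methyl-3-(prop-1-en-2-yl)cyclopentan-1-ol
Product: 6 triethyl{[(1R,2S,3R)-2-(iodomethyl)-1-methyl-3-(prop-1-en-2-yl)cyclopentyl]oxy}silane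
Conditions: Et3SiOTf, 2,6-lutidine, CH2Cl2, −78 → 0 °C
Reagents that add atoms: triethylsilyl trifluoromethanesulfonate, CC[Si](CC)(CC)OS(=O)(=O)C(F)(F)F
Why: Silylation of a tertiary alcohol with a silyl triflate and a hindered pyridine base. The ether keeps the C14 oxygen from closing a six-membered lactone onto the malonate carbonyls in steps 5 to 9 and is small enough to be removed at the end.

Step 5
Reactants: 6 triethyl{[(1R,2S,3R)-2-(iodomethyl)-1-methyl-3-(prop-1-en-2-yl)cyclopentyl]oxy}silane + 7 dimethyl malonate
Product: 8 dimethyl 2-({(1S,2R,5R)-2-methyl-5-(prop-1-en-2-yl)-2-[(triethylsilyl)oxy]cyclopentyl}methyl)propanedioate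
Conditions: NaH, 7 (3 equiv), DMF/THF, 65 °C
Reagents that add atoms: none
Why: Malonic ester alkylation (SN2) forms C7–C3; the iodide is primary and only β-branched, so a soft nucleophile in a dipolar aprotic solvent should displace it, and the excess of 7 suppresses dialkylation. No stereocentre is involved.

Step 6
Reactants: 8 dimethyl 2-({(1S,2R,5R)-2-methyl-5-(prop-1-en-2-yl)-2-[(triethylsilyl)oxy]cyclopentyl}methyl)propanedioate
Product: 9 dimethyl 2-({(1S,2R,5R)-5-(3-hydroxyprop-1-en-2-yl)-2-methyl-2-[(triethylsilyl)oxy]cyclopentyl}methyl)propanedioate
Conditions: SeO2 (cat.), t-BuOOH, CH2Cl2, 0 °C → rt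
Reagents that add atoms: tert-butyl hydroperoxide, CC(C)(C)OO
Why: Catalytic SeO2 allylic hydroxylation (ene reaction, then [2,3]-sigmatropic shift) of the 1,1-disubstituted alkene; the methyl group should react in preference to the hindered ring methine C9–H, and the double bond returns to its position. Enal formed by over-oxidation would be reduced back to 9 with NaBH4/CeCl3·7H2O.

Step 7
Reactants: 9 dimethyl 2-({(1S,2R,5R)-5-(3-hydroxyprop-1-en-2-yl)-2-methyl-2-[(triethylsilyl)oxy]cyclopentyl}methyl)propanedioate
Product: 10 2-({(1S,2R,5R)-5-(3-hydroxyprop-1-en-2-yl)-2-methyl-2-[(triethylsilyl)oxy]cyclopentyl}methyl)-3-methoxy-3-oxopropanoic acid (C3 epimers)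
Conditions: KOH (1.1 equiv), THF/H2O, 0 °C; then aq. HCl to pH 3, 0 °C
Reagents that add atoms: potassium hydroxide, [K+].[OH-]
Why: Selective monosaponification of a malonic diester; once one ester is cleaved the carboxylate protects the second from hydroxide. The configuration created at C3 is irrelevant because step 9 erases it.

Step 8
Reactants: 10 2-({(1S,2R,5R)-5-(3-hydroxyprop-1-en-2-yl)-2-methyl-2-[(triethylsilyl)oxy]cyclopentyl}methyl)-3-methoxy-3-oxopropanoic acid (C3 epimers)
Product: 11 eight-membered malonate lactone (8S,9R,14R; C3 epimers): ring C2(=O)–C3H(CO2Me)–C7H2–C8H–C9H–C10(=CH2)–CH2–O trans-fused at C8–C9 to ring C bearing C14(Me)(OSiEt3)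
Conditions: 2-methyl-6-nitrobenzoic anhydride, DMAP, Et3N, CH2Cl2, rt, slow addition of 10 (high dilution)
Reagents that add atoms: none
Why: Mixed-anhydride macrolactonisation under high dilution, a reaction type that is used for eight-membered lactones. The trans-disubstituted ring C, the sp2 carbon C10 and the planar ester restrict the chain and lower the entropic cost, and both C3 epimers are acceptable.

Step 9
Reactants: 11 eight-membered malonate lactone (8S,9R,14R; C3 epimers)
Product: 14 ring B acid ester (3R,8S,9R,14R): C3 bears a β-axial CO2H (C2) and an equatorial CO2Me (C4); C10 exocyclic methylene; C14 OSiEt3, via silyl ketene acetal 12 (not isolated), via trimethylsilyl ester 13 (not isolated)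
Conditions: LiN(SiMe3)2, Me3SiCl, THF, −78 °C → rt; then PhMe, 90 °C; aq. citric acid
Reagents that add atoms: none
Why: Ireland–Claisen rearrangement run as a ring contraction. LiN(SiMe3)2 removes the acidic C3 proton of the malonate-type lactone and Me3SiCl traps the enolate on oxygen; the silyl group can move between the two carbonyl oxygens, and only the isomer silylated on the lactone oxygen (12) holds the array C3=C2(OSi)–O–CH2–C10=C11 that can react. On warming, this array should undergo a concerted, suprafacial [3,3]-sigmatropic shift through a chair-like six-atom arrangement in which C3–C11 forms as O–CH2 breaks, driven by the carbonyl group of the silyl ester 13. The closest known reaction type is the Ireland–Claisen ring contraction of macrocyclic allylic lactones through their silyl ketene acetals, here with a 2-methylene-allyl unit so that the ring shrinks by two atoms. Ring B closes by transannular C3–C11 bonding across the eight-membered ring (8 → 6) in a transition state shaped like a bicyclo[3.3.1]nonane, with ring B as one chair and the pericyclic array as the other. The single new stereocentre, C3, is controlled by the tether: the chair of the nascent ring B is fixed by the trans-fused ring C, so the three-atom bridge C2–O–CH2 can only span the two β-axial positions at C3 and C10, which puts C2 axial on the H8 face and the methyl ester equatorial. The step needs facial selectivity at the trigonal C3 and silylation on the correct oxygen; the first is secured by this bridging geometry and the second by the silyl shuttle under Curtin–Hammett conditions. Mild aqueous acid then cleaves the silyl ester to the acid 14 without touching the Et3Si ether.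

Step 10
Reactants: 14 ring B acid ester (3R,8S,9R,14R)
Product: 15 iodolactone (3S,8S,9R,10S,14R): γ-lactone C2(=O)–O–C10 on the β face; C10 bears CH2I; C3 bears CO2Me (C4); C14 OSiEt3
Conditions: I2, NaHCO3, MeCN, 0 °C, dark
Reagents that add atoms: iodine, II
Why: Iodolactonisation (5-exo, Markovnikov); the β-axial carboxylate is the only nucleophile that can reach C10 and attacks the iodonium ion at the tertiary carbon from the β face, which sets C10 with its oxygen β-axial. The equatorial ester and the silylated C14 oxygen cannot reach the alkene.

Step 11
Reactants: 15 iodolactone (3S,8S,9R,10S,14R)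
Product: 16 methyl lactone (3S,8S,9R,10S,14R): as 15 but with CH3 in place of CH2I at C10
Conditions: Bu3SnH, AIBN (cat.), PhMe, 80 °C
Reagents that add atoms: none
Why: Radical-chain dehalogenation; the primary radical abstracts hydrogen from the tin hydride faster than a β-acyloxy shift can occur, and no alkene is left in the molecule to trap it. The C10 methyl carbinol is thus stored as the bridged lactone.

Step 12
Reactants: 16 methyl lactone (3S,8S,9R,10S,14R) + 17 5-methylhexane-2,4-dione
Product: 19 ring A triketone (3R,8S,9R,10S,14R): spiro 5-isobutyryl-6-hydroxycyclohex-5-ene-2,4-dione ring with C1H2; C10 β-OH; C14 OSiEt3, via hydroxy triketo ester 18 (not isolated)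
Conditions: 17 (3 equiv), LiN(i-Pr)2 (6 equiv), THF, −78 → 0 °C; add 16, −78 → 0 °C; then NaOMe, MeOH, 50 °C; aq. HCl
Reagents that add atoms: none
Why: Double Claisen condensation: the terminal carbanion of the dianion of 17 (second deprotonation at the methyl group) should acylate at the strained bridged lactone carbonyl C2 in preference to the hindered equatorial methyl ester, forming C1–C2 and releasing the C10 alkoxide (18). Under equilibrating methoxide the central carbon C5 then attacks the ester carbon C4 in a Dieckmann-type six-membered closure, pulled forward by formation of the acidic β-triketone enolate. No stereocentre is made; the order lactone first, ester second carries the C3 configuration of 16 into ring A.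

Step 13
Reactants: 19 ring A triketone (3R,8S,9R,10S,14R) + 20 prenyl bromide
Product: 21 14-O-triethylsilyl derivative of the target (3R,8S,9R,10S,14R): 19 with two 3-methylbut-2-enyl groups on C1
Conditions: NaOMe, MeOH, 0 °C; 20 (2.5 equiv), 0 °C → rt; aq. NH4Cl
Reagents that add atoms: none
Why: C-alkylation of a cyclic β-triketone dianion with an allylic bromide, the reaction type used for gem-dialkylation of acylphloroglucinols; after the enol, C1–H is the most acidic site and its carbanion the softest nucleophile, so both prenyl groups should enter at C1 by SN2. The tertiary alcohol is not alkylated under methoxide and no stereocentre is affected.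

Step 14
Reactants: 21 14-O-triethylsilyl derivative of the target
Product: 22 target (3R,8S,9R,10S,14R)
Conditions: HF·pyridine, pyridine, THF, 0 °C → rt
Reagents that add atoms: none
Why: Fluoride-mediated cleavage of the triethylsilyl ether, driven by the strength of the Si–F bond; the buffered reagent should leave the tertiary alcohols, the enolised triketone and the prenyl groups intact. No stereocentre is touched.

Compound list

1 | (R)-(+)-limonene | CC1=CC[C@@H](CC1)C(C)=C | starting material
2 | (3R)-6-oxo-3-(prop-1-en-2-yl)heptanal | O=CC[C@@H](CCC(C)=O)C(C)=C | intermediate
3 | (1S,2R,5R)-2-hydroxy-2-methyl-5-(prop-1-en-2-yl)cyclopentane-1-carbaldehyde | O=C[C@H]1[C@@H](CC[C@@]1(C)O)C(C)=C | intermediate (not isolated)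
4 | (1R,2R,3R)-2-(hydroxymethyl)-1-methyl-3-(prop-1-en-2-yl)cyclopentan-1-ol | OC[C@H]1[C@@H](CC[C@@]1(C)O)C(C)=C | intermediate
5 | (1R,2S,3R)-2-(iodomethyl)-1-methyl-3-(prop-1-en-2-yl)cyclopentan-1-ol | IC[C@H]1[C@@H](CC[C@@]1(C)O)C(C)=C | intermediate
6 | triethyl{[(1R,2S,3R)-2-(iodomethyl)-1-methyl-3-(prop-1-en-2-yl)cyclopentyl]oxy}silane | IC[C@H]1[C@@H](CC[C@@]1(C)O[Si](CC)(CC)CC)C(C)=C | intermediate
7 | dimethyl malonate | COC(=O)CC(=O)OC | starting material
8 | dimethyl 2-({(1S,2R,5R)-2-methyl-5-(prop-1-en-2-yl)-2-[(triethylsilyl)oxy]cyclopentyl}methyl)propanedioate | COC(=O)C(C[C@H]1[C@@H](CC[C@@]1(C)O[Si](CC)(CC)CC)C(C)=C)C(=O)OC | intermediate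
9 | dimethyl 2-({(1S,2R,5R)-5-(3-hydroxyprop-1-en-2-yl)-2-methyl-2-[(triethylsilyl)oxy]cyclopentyl}methyl)propanedioate | COC(=O)C(C[C@H]1[C@@H](CC[C@@]1(C)O[Si](CC)(CC)CC)C(=C)CO)C(=O)OC | intermediate
10 | 2-({(1S,2R,5R)-5-(3-hydroxyprop-1-en-2-yl)-2-methyl-2-[(triethylsilyl)oxy]cyclopentyl}methyl)-3-methoxy-3-oxopropanoic acid (C3 epimers) | COC(=O)C(C[C@H]1[C@@H](CC[C@@]1(C)O[Si](CC)(CC)CC)C(=C)CO)C(=O)O | intermediate
11 | eight-membered malonate lactone, (8S,9R,14R), C3 drawn as one of two usable epimers | COC(=O)[C@@H]1C[C@H]2[C@@H](CC[C@@]2(C)O[Si](CC)(CC)CC)C(=C)COC1=O | intermediate
12 | trimethylsilyl ketene acetal of 11 (C3=C2(OSiMe3)–O within the ring) | COC(=O)C=1C[C@H]2[C@@H](CC[C@@]2(C)O[Si](CC)(CC)CC)C(=C)COC=1O[Si](C)(C)C | intermediate (not isolated)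
13 | trimethylsilyl ester of 14 | COC(=O)[C@]1(C(=O)O[Si](C)(C)C)C[C@H]2[C@@H](CC[C@@]2(C)O[Si](CC)(CC)CC)C(=C)C1 | intermediate (not isolated)
14 | ring B acid ester, (3R,8S,9R,14R), β-axial CO2H (C2), equatorial CO2Me (C4), C10 methylene | COC(=O)[C@]1(C(=O)O)C[C@H]2[C@@H](CC[C@@]2(C)O[Si](CC)(CC)CC)C(=C)C1 | intermediate
15 | iodolactone, (3S,8S,9R,10S,14R), C2(=O)–O–C10 bridge on the β face, CH2I on C10 | COC(=O)[C@]12C[C@H]3[C@@H](CC[C@@]3(C)O[Si](CC)(CC)CC)[C@](CI)(C1)OC2=O | intermediate
16 | methyl lactone, (3S,8S,9R,10S,14R) | COC(=O)[C@]12C[C@H]3[C@@H](CC[C@@]3(C)O[Si](CC)(CC)CC)[C@](C)(C1)OC2=O | intermediate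
17 | 5-methylhexane-2,4-dione | CC(C)C(=O)CC(C)=O | starting material
18 | hydroxy triketo ester, (3R,8S,9R,10S,14R), β-axial 6-methyl-3,5-dioxoheptanoyl group (C2) and CO2Me (C4) on C3, C10 β-OH | COC(=O)[C@]1(C(=O)CC(=O)CC(=O)C(C)C)C[C@H]2[C@@H](CC[C@@]2(C)O[Si](CC)(CC)CC)[C@@](C)(O)C1 | intermediate (not isolated)
19 | ring A triketone with C1H2, (3R,8S,9R,10S,14R), C14 OSiEt3 | C1C(=O)[C@]2(C[C@H]3[C@@H](CC[C@@]3(C)O[Si](CC)(CC)CC)[C@@](C)(O)C2)C(=O)C(C(=O)C(C)C)=C1O | intermediate
20 | prenyl bromide (1-bromo-3-methylbut-2-ene) | CC(C)=CCBr | starting material
21 | 14-O-triethylsilyl derivative of the target, (3R,8S,9R,10S,14R) | CC(C)=CCC1(CC=C(C)C)C(=O)[C@]2(C[C@H]3[C@@H](CC[C@@]3(C)O[Si](CC)(CC)CC)[C@@](C)(O)C2)C(=O)C(C(=O)C(C)C)=C1O | intermediate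
22 | target, (3R,8S,9R,10S,14R) | CC(C)=CCC1(CC=C(C)C)C(=O)[C@]2(C[C@H]3[C@@H](CC[C@@]3(C)O)[C@@](C)(O)C2)C(=O)C(C(=O)C(C)C)=C1O | target

Total step count: 14 steps. Longest linear sequence: 14 steps (1 → 22); 7, 17 and 20 enter as commercial partners.

Least certain steps

Step 9 (key step). The ester-stabilised (push–pull) silyl ketene acetal may rearrange so slowly that C-silylation, thermal decomposition or decarboxylation of the malonate unit overtake the [3,3] shift. Part of the material may also pass through a boat-shaped ring B, which would erode the facial selectivity at C3. The fallback gives up the lactone tether and recovers the C2/C4 distinction one step later; material held as 11 can be returned to 9 by methanolysis. It sets out from 9: methyl chloroformate and pyridine give the mixed allyl methyl carbonate F1. Pd(PPh3)4 (zerovalent palladium) in THF ionises F1 and the malonate closes onto the π-allyl unit (Tsuji–Trost cyclisation) to give the ring B gem-diester F2. Saponification of both esters gives the diacid F3. Iodolactonisation, in which only the β-axial carboxyl can reach C10, gives the iodolactone acid F4. Esterification with trimethylsilyldiazomethane rejoins the route at 15.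

Step 8. Intermolecular esterification (oligomer and diolide formation) may outrun the closure of the strained eight-membered ring, and the activated malonic half-acid may be lost through ketene dimerisation or decarboxylation. The fallback closes the same ring at carbon instead of at oxygen. It sets out from 6: SeO2/t-BuOOH gives the iodo allylic alcohol F5, methyl malonyl chloride and pyridine give the mixed allyl methyl malonate F6, and Cs2CO3 in MeCN under high dilution closes C3–C7 by intramolecular malonate alkylation, rejoining the route at 11.

Step 12. The first acylation may lose its chemoselectivity, with attack at the methyl ester instead of the lactone, which would deliver ring A with the opposite configuration at C3. The second closure may also stall at 18 or proceed through oxygen to an enol lactone. The fallback fixes the connectivity by forming C4–C5 first with an acid chloride. It sets out from 16: LiOH, then acid, gives the lactone acid F7 (the lactone re-forms on acidification). Oxalyl chloride gives the acid chloride F8. MgCl2/Et3N-mediated C-acylation of 17 at its central carbon gives the triacylmethane F9. LiN(i-Pr)2 then closes C1–C2 by intramolecular Claisen attack of the acetyl methyl carbanion on the lactone carbonyl, rejoining the route at 19.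

Step 2. Dehydration of the aldol to the conjugated enal, retro-aldol reversal, or poor control of C14 may lower the amount of 4. The fallback accepts the dehydration and reinstalls the oxygen. It sets out from 2: piperidine/AcOH with heating gives the enal F10. NaBH4/CeCl3·7H2O gives the allylic alcohol F11. VO(acac)2/t-BuOOH should give the epoxy alcohol F12, with the oxygen directed by the hydroxyl and anti to the isopropenyl group. NaAlH2(OCH2CH2OMe)2 should deliver hydride to C8 with inversion to give the 1,3-diol, rejoining the route at 4.

Step 13. O-alkylation of the triketone enolate may compete with C-alkylation, and the second alkylation at the now hindered C1 may remain incomplete. The fallback sets out from 19: Pd(PPh3)4 with allyl methyl carbonate, a soft C-selective allylation, gives the C1-diallyl compound F13. Cross-metathesis with 2-methylbut-2-ene and the second-generation Grubbs catalyst converts both allyl groups into prenyl groups, rejoining the route at 21.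

Further compounds

F1 | step 9 | allyl methyl carbonate of 9 | COC(=O)C(C[C@H]1[C@@H](CC[C@@]1(C)O[Si](CC)(CC)CC)C(=C)COC(=O)OC)C(=O)OC
F2 | step 9 | ring B gem-dimethyl ester with C10 methylene, (8S,9R,14R) | COC(=O)C1(C(=O)OC)C[C@H]2[C@@H](CC[C@@]2(C)O[Si](CC)(CC)CC)C(=C)C1
F3 | step 9 | ring B gem-diacid with C10 methylene, (8S,9R,14R) | OC(=O)C1(C(=O)O)C[C@H]2[C@@H](CC[C@@]2(C)O[Si](CC)(CC)CC)C(=C)C1
F4 | step 9 | iodolactone acid (15 with CO2H in place of CO2Me) | OC(=O)[C@]12C[C@H]3[C@@H](CC[C@@]3(C)O[Si](CC)(CC)CC)[C@](CI)(C1)OC2=O
F5 | step 8 | 2-{(1R,2S,3R)-2-(iodomethyl)-3-methyl-3-[(triethylsilyl)oxy]cyclopentyl}prop-2-en-1-ol | IC[C@H]1[C@@H](CC[C@@]1(C)O[Si](CC)(CC)CC)C(=C)CO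
F6 | step 8 | methyl malonate ester of F5 (mixed allyl methyl malonate) | IC[C@H]1[C@@H](CC[C@@]1(C)O[Si](CC)(CC)CC)C(=C)COC(=O)CC(=O)OC
F7 | step 12 | lactone acid (16 with CO2H in place of CO2Me) | OC(=O)[C@]12C[C@H]3[C@@H](CC[C@@]3(C)O[Si](CC)(CC)CC)[C@](C)(C1)OC2=O
F8 | step 12 | acid chloride of F7 | ClC(=O)[C@]12C[C@H]3[C@@H](CC[C@@]3(C)O[Si](CC)(CC)CC)[C@](C)(C1)OC2=O
F9 | step 12 | triacylmethane: C4 ketone bearing CH(COCH3)(COCH(CH3)2), lactone intact | CC(=O)C(C(=O)C(C)C)C(=O)[C@]12C[C@H]3[C@@H](CC[C@@]3(C)O[Si](CC)(CC)CC)[C@](C)(C1)OC2=O
F10 | step 2 | (5S)-2-methyl-5-(prop-1-en-2-yl)cyclopent-1-ene-1-carbaldehyde | O=CC1=C(C)CC[C@H]1C(C)=C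
F11 | step 2 | [(5S)-2-methyl-5-(prop-1-en-2-yl)cyclopent-1-en-1-yl]methanol | OCC1=C(C)CC[C@H]1C(C)=C
F12 | step 2 | epoxy alcohol of F11, epoxide oxygen anti to the isopropenyl group | OC[C@@]12O[C@]1(C)CC[C@H]2C(C)=C
F13 | step 13 | C1-diallyl analogue of 21 | C=CCC1(CC=C)C(=O)[C@]2(C[C@H]3[C@@H](CC[C@@]3(C)O[Si](CC)(CC)CC)[C@@](C)(O)C2)C(=O)C(C(=O)C(C)C)=C1O
A1 | alternative 1 | (1S,2R,5R)-2-hydroxy-2-methyl-5-(prop-1-en-2-yl)cyclopentane-1-carbaldehyde (identical with 3) | O=C[C@H]1[C@@H](CC[C@@]1(C)O)C(C)=C
A2 | alternative 2 | dimethyl 2-{[(1S,5R)-2-oxo-5-(prop-1-en-2-yl)cyclopentyl]methyl}propanedioate | O=C1CC[C@@H](C(C)=C)[C@@H]1CC(C(=O)OC)C(=O)OC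
A3 | alternative 2 | cyclopent-2-en-1-one | O=C1C=CCC1
A4 | alternative 2 | dimethyl 2-methylidenepropanedioate | C=C(C(=O)OC)C(=O)OC
A5 | alternative 3 | trans-fused hydrindene gem-dimethyl ester with C10=C11 and free C14 hydroxyl, (8S,9R,14R) | COC(=O)C1(C(=O)OC)C[C@H]2[C@@H](CC[C@@]2(C)O)C(C)=C1
A6 | alternative 3 | dimethyl 2-[(2E,6R)-6-hydroxy-2,6-dimethylocta-2,7-dien-1-ylidene]propanedioate | COC(=O)C(C(=O)OC)=C/C(C)=C/CC[C@@](C)(O)C=C
A7 | alternative 3 | (R)-linalool | CC(C)=CCC[C@@](C)(O)C=C
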